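**Retrosynthetic overview**

1. The target is a germacranolide: a ten-membered carbocycle (C1–C10) with a trans γ-lactone on C6/C7. Its C1–C10 oxirane (a former E-trisubstituted alkene) and the oxygenated C5 sit across that ring in a 1,3-relationship through C10, the pattern left by a Grob-type C5–C10 scission of a trans-decalin.
2. Endgame disconnections: the C8 angelate (acylation), C11 methylene (selenoxide elimination), C5 carbinol (1,2-reduction) and C1–C10 oxirane (peracid on the E-alkene) all lead back to the 5-oxo-germacra-1(10)E,4(15)-dien-6,12-olide 28.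
3. Key disconnection: 28 ⇒ eudesmanolide 27 (1β-mesylate, tertiary 5α-alcohol, trans-decalin) by re-forming C5–C10; in the forward sense an alkoxide-triggered Wharton fragmentation.
4. 27 ⇒ 8α-silyloxy santonin-type dienone 19: ring A is reshaped by Wharton transposition, hydroxyl-directed epoxidation, inversion at C1 and a Schenck ene reaction; the lactone comes from a C6 bromide and the C12 carboxylate.
5. Ring order: ring B from (S)-carvone (carbonyl transposed so that its α′-hydroxyl becomes C8–O), ring A by Robinson annulation with ethyl vinyl ketone, then the γ-lactone, then the ten-membered ring by fragmentation, last the C1–C10 oxirane.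

Key step: step 21

Assumption (remark on the chemistry): step 10 is not relied on to control C11. Compounds 14–30 are drawn as the 11S (α-methyl) series; any 11R epimer follows the same steps and merges in step 24, where C11 becomes an enolate carbon. Eudesmane/germacrane numbering is used from compound 13 on.

**Route**

Step 1
Reactants: 1 (S)-(+)-carvone
Product: 2 trans-6-hydroxycarvone, (5R,6R)-6-hydroxy-2-methyl-5-(prop-1-en-2-yl)cyclohex-2-en-1-one
Conditions: KHMDS, THF, −78 °C; then trans-2-(phenylsulfonyl)-3-phenyloxaziridine, −78 °C; aq NH4Cl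
Reagents that add atoms: trans-2-(phenylsulfonyl)-3-phenyloxaziridine, O=S(=O)(c1ccccc1)N1OC1c1ccccc1
Why: Kinetic deprotonation occurs at the α′ methylene and the cross-conjugated enolate is hydroxylated (Davis enolate oxidation) on the face opposite the adjacent isopropenyl group, giving the trans, diequatorial and thermodynamically preferred 6-hydroxy ketone.

Step 2
Reactants: 2 trans-6-hydroxycarvone
Product: 3 trans-6-(tert-butyldimethylsilyloxy)carvone
Conditions: TBSCl, imidazole, DMF, rt
Reagents that add atoms: tert-butyldimethylsilyl chloride, CC(C)(C)[Si](C)(C)Cl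
Why: Standard silylation of the secondary α-hydroxyl gives an ether that should survive the bases, hydrides and oxidants that follow and that ends as the C8 oxygen of the target.

Step 3
Reactants: 3 trans-6-(tert-butyldimethylsilyloxy)carvone
Product: 4 2,3-epoxide of 3 (oxirane trans to the isopropenyl group)
Conditions: 30% H2O2, NaOH (cat.), MeOH, 0 °C
Reagents that add atoms: hydrogen peroxide, OO
Why: Weitz–Scheffer nucleophilic epoxidation of the enone is expected to place the oxirane trans to the isopropenyl group as in carvone itself, and its facial outcome is of no consequence because both oxirane carbons lose their configuration in steps 4 and 5.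

Step 4
Reactants: 4 epoxy ketone
Product: 5 4-(tert-butyldimethylsilyloxy)-2-methyl-5-(prop-1-en-2-yl)cyclohex-2-en-1-ol (4,5-trans)
Conditions: N2H4·H2O, AcOH (cat.), MeOH, 0 °C → rt
Reagents that add atoms: none
Why: Wharton transposition (epoxy hydrazone, loss of nitrogen with oxirane opening) moves the oxygen from the original carbonyl carbon to the former β-carbon, so the silyloxy carbon becomes γ to the new oxygen, the position required for C8 of the eudesmane.

Step 5
Reactants: 5 transposed allylic alcohol
Product: 6 (4S,5R)-4-(tert-butyldimethylsilyloxy)-2-methyl-5-(prop-1-en-2-yl)cyclohex-2-en-1-one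
Conditions: Dess–Martin periodinane, NaHCO3, CH2Cl2, rt
Reagents that add atoms: none
Why: Dess–Martin oxidation of the secondary allylic alcohol gives the transposed enone without touching the silyl ether or the isopropenyl group and removes the carbinol stereocentre.

Step 6
Reactants: 6 transposed enone
Product: 7 (2R,4S,5R)-4-(tert-butyldimethylsilyloxy)-2-methyl-5-(prop-1-en-2-yl)cyclohexanone (drawn as the all-equatorial C2 epimer)
Conditions: K-Selectride, THF, −78 °C; aq NH4Cl
Reagents that add atoms: none
Why: The bulky trialkylborohydride adds hydride in a conjugate (1,4) sense to this β-unsubstituted cyclohexenone, as it does to carvone, and the C2 centre formed on protonation is epimerisable and is reset in step 8.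

Step 7
Reactants: 7 cyclohexanone; 8 (R)-(+)-1-phenylethylamine
Product: 9 N-[(R)-1-phenylethyl] ketimine of 7
Conditions: TsOH (cat.), toluene, reflux, Dean–Stark
Reagents that add atoms: 8 (R)-1-phenylethylamine, C[C@@H](N)c1ccccc1
Why: Acid-catalysed condensation with azeotropic removal of water gives the ketimine, which equilibrates with the more substituted secondary enamine that is the reacting tautomer in step 8.

Step 8
Reactants: 9 ketimine; 10 ethyl vinyl ketone
Product: 12 2-methyl-2-(3-oxopentyl) diketone with the quaternary methyl cis to the isopropenyl group, via Michael adduct imine 11 (not isolated)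
Conditions: THF, rt; then 10% aq AcOH, rt
Reagents that add atoms: 10 ethyl vinyl ketone, CCC(=O)C=C; water, O
Why: The secondary enamine adds to the enone through a compact aza-ene-like transition state on the face dictated by the (R)-phenylethyl group (d'Angelo deracemising Michael addition), which for the dihydrocarvone substitution pattern creates the quaternary carbon (future C10) with methyl cis to the isopropenyl group, and aqueous acid then hydrolyses the adduct imine.

Step 9
Reactants: 12 diketone
Product: 13 8α-(tert-butyldimethylsilyloxy)eudesma-4,11-dien-3-one (8α-silyloxy-α-cyperone)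
Conditions: NaOMe, MeOH, 60 °C
Reagents that add atoms: none
Why: Intramolecular aldol condensation of the ethyl ketone onto the ring carbonyl completes the Robinson annulation and gives the tetrasubstituted enone (C4 methyl, C4=C5) with the 10β-methyl already fixed.

Step 10
Reactants: 13 silyloxy-α-cyperone
Product: 15 8α-(tert-butyldimethylsilyloxy)eudesm-4-ene-3,12-diol (C3 epimers), via bis-9-BBN adduct 14 (not isolated)
Conditions: 9-BBN (2.5 equiv), THF, 0 °C → rt; then NaOH, H2O2, 0 °C
Reagents that add atoms: hydrogen peroxide, OO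
Why: 9-BBN hydroborates the unhindered 1,1-disubstituted isopropenyl group at its terminal carbon and reduces the enone carbonyl in a 1,2 sense while the tetrasubstituted ring alkene is inert, so oxidative work-up gives the primary C12 alcohol and an allylic C3 alcohol whose configuration is irrelevant because step 11 reoxidises it.

Step 11
Reactants: 15 diol
Product: 16 8α-(tert-butyldimethylsilyloxy)-3-oxoeudesm-4-en-12-oic acid
Conditions: TEMPO (cat.), PhI(OAc)2, MeCN/H2O, rt
Reagents that add atoms: water, O
Why: Oxoammonium oxidation (TEMPO/PhI(OAc)2) in aqueous acetonitrile takes the primary alcohol through the aldehyde hydrate to the acid and the allylic alcohol back to the enone under near-neutral conditions that spare the silyl ether.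

Step 12
Reactants: 16 keto acid
Product: 18 8α-(tert-butyldimethylsilyloxy)-3-oxoeudesm-4-en-6α,12-olide, via 6β-bromo acid 17 (not isolated)
Conditions: NBS, AIBN (cat.), PhCF3, 80 °C; then K2CO3, DMF, 0 °C → rt
Reagents that add atoms: none
Why: Wohl–Ziegler bromination of the 4-en-3-one occurs at the γ-carbon C6 with bromine axial (β), and the carboxylate then displaces it intramolecularly with inversion (SN2, 5-exo-tet), which puts the lactone oxygen α and trans to the C7 side chain without acid that could equilibrate C6.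

Step 13
Reactants: 18 enone lactone
Product: 19 8α-(tert-butyldimethylsilyloxy)-3-oxoeudesma-1,4-dien-6α,12-olide (O-silyl artemisin)
Conditions: DDQ, dioxane, reflux
Reagents that add atoms: none
Why: DDQ in neutral dioxane dehydrogenates a 4-en-3-one through its C2 enol to the cross-conjugated 1,4-dien-3-one, the ring A of santonin.

Step 14
Reactants: 19 dienone lactone
Product: 20 1α,2α-epoxy-8α-(tert-butyldimethylsilyloxy)-3-oxoeudesm-4-en-6α,12-olide
Conditions: t-BuOOH, DBU, CH2Cl2, 0 °C → rt
Reagents that add atoms: tert-butyl hydroperoxide, CC(C)(C)OO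
Why: Weitz–Scheffer epoxidation under non-hydrolytic conditions attacks the less substituted C1=C2 bond of the cross-conjugated dienone at C1 from the α face, anti to the angular methyl on the adjacent C10.

Step 15
Reactants: 20 epoxy enone
Product: 21 1α-hydroxy-8α-(tert-butyldimethylsilyloxy)eudesma-2,4-dien-6α,12-olide
Conditions: N2H4·H2O, AcOH, MeOH, 0 °C
Reagents that add atoms: none
Why: Wharton transposition converts C3=O into C2=C3 while the C1–O bond is untouched, so the allylic alcohol keeps the 1α configuration and the product is a homoannular 2,4-diene.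

Step 16
Reactants: 21 dienol
Product: 22 2α,3α-epoxy-1α-hydroxy-8α-(tert-butyldimethylsilyloxy)eudesm-4-en-6α,12-olide
Conditions: VO(acac)2 (cat.), t-BuOOH, CH2Cl2, 0 °C
Reagents that add atoms: tert-butyl hydroperoxide, CC(C)(C)OO
Why: Vanadium-catalysed epoxidation is directed by the pseudoaxial allylic 1α-hydroxyl to the adjacent C2=C3 bond and to its α face, leaving the more substituted but only homoallylic C4=C5 bond alone.

Step 17
Reactants: 22 cis-epoxy alcohol
Product: 23 2α,3α-epoxy-1-oxo-8α-(tert-butyldimethylsilyloxy)eudesm-4-en-6α,12-olide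
Conditions: Dess–Martin periodinane, NaHCO3, CH2Cl2, 0 °C → rt
Reagents that add atoms: none
Why: Buffered Dess–Martin oxidation removes the wrongly configured C1 carbinol without opening the vinyl oxirane.

Step 18
Reactants: 23 epoxy ketone
Product: 24 2α,3α-epoxy-1β-hydroxy-8α-(tert-butyldimethylsilyloxy)eudesm-4-en-6α,12-olide
Conditions: NaBH4, CeCl3·7H2O, MeOH, −78 °C
Reagents that add atoms: none
Why: Luche reduction should deliver hydride to C1 from the α face, away from the angular methyl on the neighbouring quaternary C10, to give the equatorial 1β-alcohol trans to the oxirane, which is also the sense usually found for cerium-mediated borohydride reduction of cyclic α,β-epoxy ketones.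

Step 19
Reactants: 24 trans-epoxy alcohol
Product: 26 2α,3α-epoxy-1β,5α-dihydroxy-8α-(tert-butyldimethylsilyloxy)eudesm-4(15)-en-6α,12-olide, via 5α-hydroperoxide 25 (not isolated)
Conditions: O2, hν, tetraphenylporphyrin (cat.), CH2Cl2, −20 °C; then PPh3, −20 °C → rt
Reagents that add atoms: oxygen, O=O
Why: Singlet oxygen adds to the tetrasubstituted C4=C5 bond from the α face opposite the angular methyl (Schenck ene reaction), and because the only allylic hydrogens within reach of an α-bound oxygen are those of the C4 methyl (H3 and H6 are both β) the double bond moves to C4=C15 and the C5α hydroperoxide is reduced in the flask to the tertiary alcohol, which fixes the trans ring fusion.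

Step 20
Reactants: 26 diol
Product: 27 2α,3α-epoxy-5α-hydroxy-1β-mesyloxy-8α-(tert-butyldimethylsilyloxy)eudesm-4(15)-en-6α,12-olide
Conditions: MsCl, Et3N, CH2Cl2, −20 °C
Reagents that add atoms: methanesulfonyl chloride, CS(=O)(=O)Cl
Why: Sulfene-mediated mesylation selects the secondary equatorial 1β-hydroxyl over the tertiary C5 hydroxyl, and triethylamine is too weak a base to trigger the fragmentation.

Step 21
Reactants: 27 hydroxy mesylate
Product: 28 2,3-epoxy-5-oxo-8α-(tert-butyldimethylsilyloxy)germacra-1(10)E,4(15)-dien-6α,12-olide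
Conditions: t-BuOK (about 1 equiv), t-BuOH/THF, 0 °C, short contact; pH 7 buffer
Reagents that add atoms: none
Why: Deprotonation of the tertiary C5 hydroxyl gives an alkoxide whose oxygen lone pair, the C5–C10 σ bond and the C1–O bond of the equatorial 1β-mesylate are antiperiplanar across the trans ring fusion, so C5=O forms, C5–C10 breaks and mesylate leaves C1 in one concerted 1,4-elimination. This is the Wharton fragmentation of a decalin 1,3-diol monosulfonate, a Grob-type fragmentation and the established way from trans-decalins to E-cyclodecenones. The ten-membered carbocycle is not closed by bond formation but unveiled by scission of the shared C5–C10 bond, so no macrocyclisation is involved. No stereocentre is created; the element set here is the C1=C10 geometry, which is E because the axial H1 and the axial C10 methyl are anti in 27 and therefore end up trans, leaving C2 and C9 trans as well. The selectivity needed is fragmentation over elimination, substitution or lactone acyl shift, and it is secured by the locked antiperiplanar array, by the lack of an anti hydrogen on the oxirane carbon C2 and by the irreversibility of C–C cleavage relative to reversible O6-to-O5 acyl transfer. A brief, cold reaction with about one equivalent of base limits exposure of the α-methylene ketone and of the epimerisable C6 centre in 28.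

Step 22
Reactants: 28 germacradienone
Product: 29 (1R,10R)-1,10:2,3-diepoxy-5-oxo-8α-(tert-butyldimethylsilyloxy)germacr-4(15)-en-6α,12-olide
Conditions: mCPBA, NaHCO3, CH2Cl2, 0 °C, directly after step 21
Reagents that add atoms: 3-chloroperbenzoic acid, O=C(OO)c1cccc(Cl)c1
Why: Prilezhaev epoxidation selects the electron-rich trisubstituted C1=C10 bond over the enone C4=C15 bond and attacks its exposed outer face, the one from which the mesylate departed, giving the trans oxirane, while buffer and low temperature protect the vinyl oxirane and forestall Cope rearrangement of the cis-divinyl oxirane in 28.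

Step 23
Reactants: 29 diepoxy enone
Product: 30 (5S)-1,10:2,3-diepoxy-5-hydroxy-8α-(tert-butyldimethylsilyloxy)germacr-4(15)-en-6α,12-olide
Conditions: NaBH4, CeCl3·7H2O, MeOH, −78 °C
Reagents that add atoms: none
Why: Luche conditions reduce the enone carbonyl in a 1,2 sense, and hydride is expected to approach antiperiplanar to the electron-withdrawing C6–O bond of the lactone (polar Felkin–Anh control), which gives the 5,6-syn (5S) allylic alcohol of the target.

Step 24
Reactants: 30 allylic alcohol
Product: 31 11-phenylseleno derivative of 30 (selenium anti to H7)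
Conditions: LDA (2.2 equiv), THF, −78 °C; then PhSeBr, −78 °C
Reagents that add atoms: phenylselenyl bromide, Br[Se]c1ccccc1
Why: Two equivalents of LDA form the C5 alkoxide and the lactone enolate, and the enolate is selenenylated at C11 on the face opposite H7 of the trans-fused lactone (enolate selenenylation), so both C11 epimers of 30 converge on one selenide.

Step 25
Reactants: 31 selenide
Product: 33 (5S)-1,10:2,3-diepoxy-5-hydroxy-8α-(tert-butyldimethylsilyloxy)germacra-4(15),11(13)-dien-6α,12-olide, via selenoxide 32 (not isolated)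
Conditions: 30% H2O2, pyridine, CH2Cl2, 0 °C → rt
Reagents that add atoms: none
Why: Oxidation to the selenoxide is followed by spontaneous syn elimination (Grieco α-methylenation), which can only take a hydrogen from the C11 methyl because H7 is anti to selenium, giving the exocyclic C11=C13 bond.

Step 26
Reactants: 33 silyl ether
Product: 34 (5S)-1,10:2,3-diepoxy-5,8α-dihydroxygermacra-4(15),11(13)-dien-6α,12-olide
Conditions: TBAF, AcOH, THF, 0 °C → rt
Reagents that add atoms: none
Why: Fluoride cleaves the silyl ether, and acetic acid buffers the alkoxide so that neither the α-methylene lactone nor the oxiranes are attacked.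

Step 27
Reactants: 34 diol; 35 angelic acid
Product: 37 target, 8α-angeloyloxy-(1R,10R)-1,10:2,3-diepoxy-(5S)-5-hydroxygermacra-4(15),11(13)-dien-6α,12-olide, via mixed angelic anhydride 36 (not isolated)
Conditions: 35, 2,4,6-trichlorobenzoyl chloride, Et3N, toluene, rt; then 34, 80 °C
Reagents that add atoms: 35 angelic acid, C/C=C(/C)C(=O)O
Why: Yamaguchi-type acylation with the preformed mixed anhydride should esterify the more accessible C8 hydroxyl in preference to the C5 hydroxyl, which is flanked by the C4 alkene and the lactone-bearing C6 and is deactivated by the neighbouring acyloxy group, and this activation mode best preserves the Z geometry of the angelate.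

**Compound list**

1 | (S)-(+)-carvone | CC(=C)[C@@H]1CC(=O)C(C)=CC1 | starting material
2 | trans-6-hydroxycarvone | CC(=C)[C@@H]1[C@@H](O)C(=O)C(C)=CC1 | intermediate
3 | trans-6-(tert-butyldimethylsilyloxy)carvone | CC(=C)[C@@H]1[C@@H](O[Si](C)(C)C(C)(C)C)C(=O)C(C)=CC1 | intermediate
4 | 2,3-epoxide of 3, oxirane trans to isopropenyl | CC(=C)[C@@H]1[C@@H](O[Si](C)(C)C(C)(C)C)C(=O)[C@@]2(C)O[C@H]2C1 | intermediate
5 | 4-silyloxy-2-methyl-5-isopropenylcyclohex-2-en-1-ol | CC(=C)[C@@H]1[C@@H](O[Si](C)(C)C(C)(C)C)C=C(C)[C@@H](O)C1 | intermediate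
6 | (4S,5R)-4-silyloxy-2-methyl-5-isopropenylcyclohex-2-en-1-one | CC(=C)[C@@H]1[C@@H](O[Si](C)(C)C(C)(C)C)C=C(C)C(=O)C1 | intermediate
7 | (2R,4S,5R)-4-silyloxy-2-methyl-5-isopropenylcyclohexanone | CC(=C)[C@@H]1[C@@H](O[Si](C)(C)C(C)(C)C)C[C@@H](C)C(=O)C1 | intermediate
8 | (R)-(+)-1-phenylethylamine | C[C@@H](N)c1ccccc1 | starting material
9 | N-[(R)-1-phenylethyl] ketimine of 7 | C[C@@H](N=C1C[C@H](C(C)=C)[C@@H](O[Si](C)(C)C(C)(C)C)C[C@H]1C)c1ccccc1 | intermediate
10 | ethyl vinyl ketone | CCC(=O)C=C | starting material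
11 | Michael adduct imine | C[C@@H](N=C1C[C@H](C(C)=C)[C@@H](O[Si](C)(C)C(C)(C)C)C[C@@]1(C)CCC(=O)CC)c1ccccc1 | intermediate
12 | 2-methyl-2-(3-oxopentyl) diketone | O=C1C[C@H](C(C)=C)[C@@H](O[Si](C)(C)C(C)(C)C)C[C@@]1(C)CCC(=O)CC | intermediate
13 | 8α-silyloxyeudesma-4,11-dien-3-one | CC1=C2C[C@H](C(C)=C)[C@@H](O[Si](C)(C)C(C)(C)C)C[C@@]2(C)CCC1=O | intermediate
14 | bis-9-BBN adduct (C12–B and C3–O–B) | CC1=C2C[C@H]([C@H](C)CB3C4CCCC3CCC4)[C@@H](O[Si](C)(C)C(C)(C)C)C[C@@]2(C)CCC1OB5C6CCCC5CCC6 | intermediate
15 | 8α-silyloxyeudesm-4-ene-3,12-diol | CC1=C2C[C@H]([C@H](C)CO)[C@@H](O[Si](C)(C)C(C)(C)C)C[C@@]2(C)CCC1O | intermediate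
16 | 8α-silyloxy-3-oxoeudesm-4-en-12-oic acid | CC1=C2C[C@H]([C@H](C)C(=O)O)[C@@H](O[Si](C)(C)C(C)(C)C)C[C@@]2(C)CCC1=O | intermediate
17 | 6β-bromo-8α-silyloxy-3-oxoeudesm-4-en-12-oic acid | CC1=C2[C@H](Br)[C@H]([C@H](C)C(=O)O)[C@@H](O[Si](C)(C)C(C)(C)C)C[C@@]2(C)CCC1=O | intermediate
18 | 8α-silyloxy-3-oxoeudesm-4-en-6α,12-olide | C[C@@H]1C(=O)O[C@H]2[C@H]1[C@@H](O[Si](C)(C)C(C)(C)C)C[C@@]3(C)CCC(=O)C(C)=C23 | intermediate
19 | 8α-silyloxy-3-oxoeudesma-1,4-dien-6α,12-olide | C[C@@H]1C(=O)O[C@H]2[C@H]1[C@@H](O[Si](C)(C)C(C)(C)C)C[C@@]3(C)C=CC(=O)C(C)=C23 | intermediate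
20 | 1α,2α-epoxy-8α-silyloxy-3-oxoeudesm-4-en-6α,12-olide | C[C@@H]1C(=O)O[C@H]2[C@H]1[C@@H](O[Si](C)(C)C(C)(C)C)C[C@@]3(C)[C@H]4O[C@H]4C(=O)C(C)=C23 | intermediate
21 | 1α-hydroxy-8α-silyloxyeudesma-2,4-dien-6α,12-olide | C[C@@H]1C(=O)O[C@H]2[C@H]1[C@@H](O[Si](C)(C)C(C)(C)C)C[C@@]3(C)[C@@H](O)C=CC(C)=C23 | intermediate
22 | 2α,3α-epoxy-1α-hydroxy-8α-silyloxyeudesm-4-en-6α,12-olide | C[C@@H]1C(=O)O[C@H]2[C@H]1[C@@H](O[Si](C)(C)C(C)(C)C)C[C@@]3(C)[C@@H](O)[C@H]4O[C@H]4C(C)=C23 | intermediate
23 | 2α,3α-epoxy-1-oxo-8α-silyloxyeudesm-4-en-6α,12-olide | C[C@@H]1C(=O)O[C@H]2[C@H]1[C@@H](O[Si](C)(C)C(C)(C)C)C[C@@]3(C)C(=O)[C@H]4O[C@H]4C(C)=C23 | intermediate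
24 | 2α,3α-epoxy-1β-hydroxy-8α-silyloxyeudesm-4-en-6α,12-olide | C[C@@H]1C(=O)O[C@H]2[C@H]1[C@@H](O[Si](C)(C)C(C)(C)C)C[C@@]3(C)[C@H](O)[C@H]4O[C@H]4C(C)=C23 | intermediate
25 | 5α-hydroperoxy-2α,3α-epoxy-1β-hydroxy-8α-silyloxyeudesm-4(15)-en-6α,12-olide | C[C@@H]1C(=O)O[C@H]2[C@H]1[C@@H](O[Si](C)(C)C(C)(C)C)C[C@@]3(C)[C@H](O)[C@H]4O[C@H]4C(=C)[C@]23OO | intermediate
26 | 2α,3α-epoxy-1β,5α-dihydroxy-8α-silyloxyeudesm-4(15)-en-6α,12-olide | C[C@@H]1C(=O)O[C@H]2[C@H]1[C@@H](O[Si](C)(C)C(C)(C)C)C[C@@]3(C)[C@H](O)[C@H]4O[C@H]4C(=C)[C@]23O | intermediate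
27 | 2α,3α-epoxy-5α-hydroxy-1β-mesyloxy-8α-silyloxyeudesm-4(15)-en-6α,12-olide | C[C@@H]1C(=O)O[C@H]2[C@H]1[C@@H](O[Si](C)(C)C(C)(C)C)C[C@@]3(C)[C@H](OS(C)(=O)=O)[C@H]4O[C@H]4C(=C)[C@]23O | intermediate
28 | 2,3-epoxy-5-oxo-8α-silyloxygermacra-1(10)E,4(15)-dien-6α,12-olide | C[C@@H]1C(=O)O[C@H]2[C@H]1[C@@H](O[Si](C)(C)C(C)(C)C)C/C(C)=C/[C@H]3O[C@H]3C(=C)C2=O | intermediate
29 | (1R,10R)-1,10:2,3-diepoxy-5-oxo-8α-silyloxygermacr-4(15)-en-6α,12-olide | C[C@@H]1C(=O)O[C@H]2[C@H]1[C@@H](O[Si](C)(C)C(C)(C)C)C[C@@]3(C)O[C@@H]3[C@H]4O[C@H]4C(=C)C2=O | intermediate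
30 | (5S)-1,10:2,3-diepoxy-5-hydroxy-8α-silyloxygermacr-4(15)-en-6α,12-olide | C[C@@H]1C(=O)O[C@H]2[C@H]1[C@@H](O[Si](C)(C)C(C)(C)C)C[C@@]3(C)O[C@@H]3[C@H]4O[C@H]4C(=C)[C@@H]2O | intermediate
31 | 11-phenylseleno derivative of 30 | C[C@]1([Se]c5ccccc5)C(=O)O[C@H]2[C@H]1[C@@H](O[Si](C)(C)C(C)(C)C)C[C@@]3(C)O[C@@H]3[C@H]4O[C@H]4C(=C)[C@@H]2O | intermediate
32 | selenoxide of 31 | C[C@]1([Se](=O)c5ccccc5)C(=O)O[C@H]2[C@H]1[C@@H](O[Si](C)(C)C(C)(C)C)C[C@@]3(C)O[C@@H]3[C@H]4O[C@H]4C(=C)[C@@H]2O | intermediate
33 | (5S)-1,10:2,3-diepoxy-5-hydroxy-8α-silyloxygermacra-4(15),11(13)-dien-6α,12-olide | C=C1C(=O)O[C@H]2[C@H]1[C@@H](O[Si](C)(C)C(C)(C)C)C[C@@]3(C)O[C@@H]3[C@H]4O[C@H]4C(=C)[C@@H]2O | intermediate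
34 | (5S)-1,10:2,3-diepoxy-5,8α-dihydroxygermacra-4(15),11(13)-dien-6α,12-olide | C=C1C(=O)O[C@H]2[C@H]1[C@@H](O)C[C@@]3(C)O[C@@H]3[C@H]4O[C@H]4C(=C)[C@@H]2O | intermediate
35 | angelic acid, (Z)-2-methylbut-2-enoic acid | C/C=C(/C)C(=O)O | starting material
36 | angelic 2,4,6-trichlorobenzoic anhydride | C/C=C(/C)C(=O)OC(=O)c1c(Cl)cc(Cl)cc1Cl | intermediate
37 | EANPDB:COMP_00179, the 8α-angelate of 34 | C=C1C(=O)O[C@H]2[C@H]1[C@@H](OC(=O)/C(C)=C\C)C[C@@]3(C)O[C@@H]3[C@H]4O[C@H]4C(=C)[C@@H]2O | target

**Count and risks**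

Total step count: 27. Longest linear sequence: 27 steps, from (S)-carvone 1 to target 37.

The three steps most likely to fail:

Step 21 (key step). The external base may damage substrate or product faster than the alkoxide fragments: acyl shift of the lactone from O6 to the C5 alkoxide, conjugate addition to the new α-methylene ketone, or epimerisation at C6 next to the new carbonyl. Fallback: set out from 27 and cap the tertiary hydroxyl with TMS-imidazole (or TMSOTf/2,6-lutidine) to give the 1β-mesyloxy-5α-trimethylsilyloxy compound F1. Anhydrous TBAF or TASF in THF at −78 °C then cleaves the tertiary trimethylsilyl ether far faster than the secondary TBS ether and releases the alkoxide with no other base present, so that fragmentation is the only open pathway and the route rejoins at 28.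

Step 23. Facial selectivity of hydride delivery to a conformationally mobile ten-membered enone may be poor or reversed, giving the C5 epimer. Fallback: set out from 29 and carry the reduction through to the (5R)-epimeric alcohol F2. Invert it by Mitsunobu reaction with 4-nitrobenzoic acid (PPh3, DIAD, THF, 0 °C) to the (5S)-4-nitrobenzoate F3, and remove the ester with K2CO3 in methanol to rejoin the route at 30.

Step 27. Discrimination between the C8 and C5 hydroxyls may be incomplete (acylation at C5 or twice), and prolonged heating may isomerise the angelate towards the tiglate. Fallback: set out from 34 and oxidise only the allylic C5 carbinol with MnO2 in CH2Cl2 to the 5-oxo-8α-hydroxy compound F4. Acylate its single remaining hydroxyl with the same mixed anhydride to the 8α-angelate enone F5, then restore the C5 carbinol by Luche reduction at −78 °C, which is fast enough at the enone carbonyl to spare the α-methylene lactone, to arrive at 37.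

**Further compounds**

F1 | step 21 | 2α,3α-epoxy-1β-mesyloxy-5α-trimethylsilyloxy-8α-(tert-butyldimethylsilyloxy)eudesm-4(15)-en-6α,12-olide | C[C@@H]1C(=O)O[C@H]2[C@H]1[C@@H](O[Si](C)(C)C(C)(C)C)C[C@@]3(C)[C@H](OS(C)(=O)=O)[C@H]4O[C@H]4C(=C)[C@]23O[Si](C)(C)C
F2 | step 23 | (5R)-epimer of 30 | C[C@@H]1C(=O)O[C@H]2[C@H]1[C@@H](O[Si](C)(C)C(C)(C)C)C[C@@]3(C)O[C@@H]3[C@H]4O[C@H]4C(=C)[C@H]2O
F3 | step 23 | (5S)-4-nitrobenzoate of 30 | C[C@@H]1C(=O)O[C@H]2[C@H]1[C@@H](O[Si](C)(C)C(C)(C)C)C[C@@]3(C)O[C@@H]3[C@H]4O[C@H]4C(=C)[C@@H]2OC(=O)c5ccc(cc5)[N+](=O)[O-]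
F4 | step 27 | (1R,10R)-1,10:2,3-diepoxy-8α-hydroxy-5-oxogermacra-4(15),11(13)-dien-6α,12-olide | C=C1C(=O)O[C@H]2[C@H]1[C@@H](O)C[C@@]3(C)O[C@@H]3[C@H]4O[C@H]4C(=C)C2=O
F5 | step 27 | 8α-angeloyloxy-(1R,10R)-1,10:2,3-diepoxy-5-oxogermacra-4(15),11(13)-dien-6α,12-olide | C=C1C(=O)O[C@H]2[C@H]1[C@@H](OC(=O)/C(C)=C\C)C[C@@]3(C)O[C@@H]3[C@H]4O[C@H]4C(=C)C2=O
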